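Start from 4 percentage points: the fall of target in the grey run between 3.00 h and 10.0 h.

common to all: gas phase 51 mM (held)
- grey: solid substrate 0.80 M; the very flask that is asked about, followed so far
- green: solid substrate 0.54 M; run made earlier
- flask: solid substrate 0.80 M; time 20 h

| run | time / h | target / % |
|---|---|---|
| grey | 0.833 | 66 |
| grey | 1.50 | 84 |
| grey | 3.00 | 91 |
| grey | 5.00 | 90 |
| grey | 10.0 | 87 |
| green | 0.667 | 64 |
| green | 1.33 | 84 |
| green | 2.50 | 92 |
| green | 4.00 | 90 |
| green | 8.00 | 93 |

(each reading ± 2 percentage points)

- solid, in amounts per volume of the solution: solid substrate
- the numbers in the tables scatter by 2 percentage points (one standard deviation)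
- at the start none of the gas phase is in solution
- at the start none of the solid substrate is in solution

1. target at 20 h, in percent of the solid substrate charged
2. concentration of dissolved gas in solution at 20 h, in percent of saturation

Set that fall against the scatter of a difference of two readings, 2.8 points: it comes to 1.41 such units, which is weak evidence. The green run then moves the other way, up 1 point between 2.50 h and 8.00 h. So read no loss of target. Average the late readings instead: grey gives 89.3% and green 91.7%. Pool them into the plateau yield, the level target holds after its rise ends: 90.5%, with a standard error of 0.82 points. My reckoning for the grey flask at 20 h is that plateau. For the dissolved gas I make no reckoning of my own.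

The forecast says 85% and 98%, and reads the drift differently: “That suggests a slow loss of target”.

The flask gives 90.3% and 97.3%.

    gas phase ⇌ dissolved gas, rate k1*(csat - [dissolved gas]) (kL = 0.130 s⁻¹)
    starting material + dissolved gas → target (k = 0.0110 M⁻¹ s⁻¹)
    starting material → side product (k = 5.70 × 10⁻⁵ s⁻¹)
    2 dissolved gas → homo dimer (k = 0.0360 M⁻¹ s⁻¹)
    solid substrate ⇌ starting material, rate k5*(cs5 - [starting material]) while solid is left; crystals form when [starting material] > cs5 (solubility = 0.520 M, k = 0.00250 s⁻¹)

Target in the flask stands 5.3 points above the forecast. In the scheme, target is made by one step and consumed by none. Stop the same flask at 12 h: that time also lies past the end of the rise, so the plateau yield says 90.5%. Stopped there, the flask holds 90.3% of target, with 0% left of the solid substrate, the limiting reagent, solid or dissolved.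

(The readings stem from a simulated flask for an exercise, and the scatter is random.)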